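**Plan**

- Numbering: unit 1 is the flavone with the 4-methoxyphenyl ring and unit 2 the flavone with the 4-hydroxyphenyl ring; each has a benzo ring A, a pyranone ring C and an aryl ring B.
- Enabling feature: ring A of unit 1 is a 1,3,5-trioxygenated benzene (oxygens on C5, C7 and C8a) whose C8, flanked by the C7 and C8a oxygens, carries ring A of unit 2. A vinylketene and an aryl ynol ether assemble exactly this pattern.
- Retrosynthesis: the ethers are cleaved last. Ring C of unit 2 is cut at O1–C2, C3–C4 and C4–C4a (iodoresorcinol, CO, arylalkyne). Ring C of unit 1 is cut at the same three bonds (salicylaldehyde plus arylacetylide). Ring A of unit 1 is then cut at C7–C8 and C4a–C8a into an aryl siloxyalkyne and 3-ethoxycyclobutenone. The 8,8'' axis is never disconnected; it descends from an aryl–CHO bond.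
- Forward order: ring A of unit 2 is bought as 5-methoxyresorcinol and carried to the siloxyalkyne (steps 1–4). Ring A of unit 1 arises in step 5. Rings C and B of unit 1 are attached in steps 8–10, those of unit 2 in steps 11–13, and step 14 unmasks the phenols.
- Stereochemistry: the target has no stereocentre. The carbinol centre of step 9 is transient, and the hindered axis forms as the racemate.

Key step: step 5

Assumption: the target SMILES carries no descriptor for the tetra-ortho-oxygenated 8,8'' axis, so the axis is treated as unspecified and the racemic atropisomer mixture is the goal.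

**Route**

Step 1
Reactants: 1 5-methoxyresorcinol (5-methoxybenzene-1,3-diol)
Product: 2 1-methoxy-3,5-bis(methoxymethoxy)benzene
Conditions: NaH, MOMCl, DMF, 0 °C → rt
Reagents that add atoms: chloromethyl methyl ether, COCCl
Why: Williamson etherification of both phenoxides with the reactive α-chloro ether should be clean, and the acetal groups later act as ortho-directing groups and as acid-labile masks orthogonal to benzyl ethers.

Step 2
Reactants: 2 1-methoxy-3,5-bis(methoxymethoxy)benzene
Product: 4 4-methoxy-2,6-bis(methoxymethoxy)benzaldehyde, via aryllithium 3 (not isolated)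
Conditions: n-BuLi, TMEDA, THF, 0 °C; DMF, 0 °C → rt; H2O
Reagents that add atoms: N,N-dimethylformamide, CN(C)C=O
Why: Directed ortho-metalation should occur at the C–H between the two OMOM groups, which direct cooperatively and more strongly than OMe, and Bouveault formylation of aryllithium 3 with DMF then gives the aldehyde.

Step 3
Reactants: 4 4-methoxy-2,6-bis(methoxymethoxy)benzaldehyde
Product: 5 2-ethynyl-5-methoxy-1,3-bis(methoxymethoxy)benzene
Conditions: dimethyl (1-diazo-2-oxopropyl)phosphonate, K2CO3, MeOH, rt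
Reagents that add atoms: dimethyl (1-diazo-2-oxopropyl)phosphonate, COP(=O)(OC)C(=[N+]=[N-])C(C)=O
Why: The Ohira–Bestmann variant of the Seyferth–Gilbert homologation converts non-enolisable aryl aldehydes into terminal alkynes under mild base that leaves the acetals untouched.

Step 4
Reactants: 5 2-ethynyl-5-methoxy-1,3-bis(methoxymethoxy)benzene
Product: 8 triisopropyl({[4-methoxy-2,6-bis(methoxymethoxy)phenyl]ethynyl}oxy)silane, via lithium acetylide 6 (not isolated), via lithium ynolate 7 (not isolated)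
Conditions: LiN(SiMe3)2, THF, −78 °C; t-BuOOLi (from t-BuOOH and LiN(SiMe3)2), −78 → 0 °C; i-Pr3SiOTf, −78 °C
Reagents that add atoms: tert-butyl hydroperoxide, CC(C)(C)OO; triisopropylsilyl trifluoromethanesulfonate, CC(C)[Si](OS(=O)(=O)C(F)(F)F)(C(C)C)C(C)C
Why: Electrophilic oxygenation of a lithium acetylide by lithium tert-butyl peroxide is an established route to ynolates, and the bulky silyl triflate traps ynolate 7 on oxygen at low temperature to give the siloxyalkyne.

Step 5
Reactants: 8 triisopropyl({[4-methoxy-2,6-bis(methoxymethoxy)phenyl]ethynyl}oxy)silane; 9 3-ethoxycyclobut-2-en-1-one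
Product: 14 4-ethoxy-4'-methoxy-2',6'-bis(methoxymethoxy)-6-[(triisopropylsilyl)oxy]biphenyl-2-ol, via vinylketene 10 (not isolated), via vinylcyclobutenone 11 (not isolated), via dienylketene 12 (not isolated), via cyclohexadienone 13 (not isolated)
Conditions: 9 (1.3 equiv), degassed toluene, 80 °C then 110 °C, sealed tube
Reagents that add atoms: none
Why: Proposed new method: heat should open 9 by four-electron electrocyclic cleavage to the (1-ethoxyvinyl)ketene 10, whose carbonyl carbon is attacked by the nucleophilic, aryl-bearing carbon of siloxyalkyne 8, so that the [2+2] adduct 11 has the aryl carbon bonded to the C=O carbon and the silyloxy carbon bonded to the ring CH. A second four-electron opening gives dienylketene 12, which closes ring A of unit 1 by thermal six-electron disrotatory electrocyclization to dienone 13 and tautomerises to phenol 14; overall the C7–C8 and C4a–C8a bonds are made. The closest known reaction is the Danheiser benzannulation of 3-alkylcyclobutenones with siloxyalkynes to resorcinol monosilyl ethers, which has not been shown for a 3-alkoxycyclobutenone or for a di-ortho-substituted aryl siloxyalkyne. No stereocentre is formed; the selectivity required is the regiochemistry of the ketene–alkyne union, secured by the oxygen-induced polarisation of the ynol ether and reinforced by the electron-rich aryl group, which places the aryl carbon between the hydroxyl and silyloxy carbons and the ethoxy carbon para to it. The linear alkyne holds the two ortho acetal groups away from the reacting carbons, and the crowded axis bond is already present in 8, so no hindered coupling is needed.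

Step 6
Reactants: 14 4-ethoxy-4'-methoxy-2',6'-bis(methoxymethoxy)-6-[(triisopropylsilyl)oxy]biphenyl-2-ol
Product: 15 {[6-(benzyloxy)-4-ethoxy-4'-methoxy-2',6'-bis(methoxymethoxy)biphenyl-2-yl]oxy}triisopropylsilane
Conditions: NaH, BnBr, n-Bu4NI (cat.), DMF, 0 °C → rt
Reagents that add atoms: benzyl bromide, BrCc1ccccc1
Why: Williamson benzylation of the single free phenol uses the oxygen differentiation delivered by the benzannulation to mono-protect what would otherwise be a symmetric resorcinol, the hindered silyl ether and the acetals being stable to the base.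

Step 7
Reactants: 15 {[6-(benzyloxy)-4-ethoxy-4'-methoxy-2',6'-bis(methoxymethoxy)biphenyl-2-yl]oxy}triisopropylsilane
Product: 16 6-(benzyloxy)-4-ethoxy-4'-methoxy-2',6'-bis(methoxymethoxy)biphenyl-2-ol
Conditions: n-Bu4NF, THF, 0 °C; H2O
Reagents that add atoms: none
Why: Fluoride-induced desilylation of the aryl silyl ether frees the one oxygen that is to become O1 of unit 1 without affecting benzyl, ethyl or acetal ethers.

Step 8
Reactants: 16 6-(benzyloxy)-4-ethoxy-4'-methoxy-2',6'-bis(methoxymethoxy)biphenyl-2-ol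
Product: 17 4-(benzyloxy)-6-ethoxy-2-hydroxy-3-[4-methoxy-2,6-bis(methoxymethoxy)phenyl]benzaldehyde
Conditions: MgCl2, Et3N, (CH2O)n, MeCN, reflux
Reagents that add atoms: paraformaldehyde (as formaldehyde), C=O
Why: The Casnati–Skattebøl formylation delivers formaldehyde within a magnesium phenoxide and therefore reacts only ortho to a free phenol, so the single open ortho position (the future C4a of unit 1) is formylated while the fully etherified ring cannot react.

Step 9
Reactants: 17 4-(benzyloxy)-6-ethoxy-2-hydroxy-3-[4-methoxy-2,6-bis(methoxymethoxy)phenyl]benzaldehyde; 18 1-ethynyl-4-methoxybenzene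
Product: 20 3-(benzyloxy)-5-ethoxy-6-[1-hydroxy-3-(4-methoxyphenyl)prop-2-yn-1-yl]-2-[4-methoxy-2,6-bis(methoxymethoxy)phenyl]phenol (racemic carbinol), via lithium arylacetylide 19 (not isolated)
Conditions: 18 (3 equiv), n-BuLi, THF, −78 °C; then 17, −78 → 0 °C; H2O; crude product used directly
Reagents that add atoms: none
Why: 1,2-Addition of excess lithium acetylide to a salicylaldehyde tolerates the phenoxide formed by the first equivalent and should give the propargylic alcohol, whose new carbinol centre arises without control as the racemate and is erased by the oxidation in step 10.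

Step 10
Reactants: 20 3-(benzyloxy)-5-ethoxy-6-[1-hydroxy-3-(4-methoxyphenyl)prop-2-yn-1-yl]-2-[4-methoxy-2,6-bis(methoxymethoxy)phenyl]phenol
Product: 22 7-(benzyloxy)-5-ethoxy-2-(4-methoxyphenyl)-8-[4-methoxy-2,6-bis(methoxymethoxy)phenyl]-4H-chromen-4-one, via ynone 21 (not isolated)
Conditions: MnO2, CH2Cl2, rt; filter; K2CO3, acetone, 56 °C
Reagents that add atoms: none
Why: MnO2 oxidises the benzylic propargylic alcohol chemoselectively to ynone 21, and in an aprotic medium the ortho phenoxide should add to the ynone in the 6-endo-dig sense (oxa-Michael addition) to close ring C of unit 1.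

Step 11
Reactants: 22 7-(benzyloxy)-5-ethoxy-2-(4-methoxyphenyl)-8-[4-methoxy-2,6-bis(methoxymethoxy)phenyl]-4H-chromen-4-one
Product: 23 7-(benzyloxy)-8-(2,6-dihydroxy-4-methoxyphenyl)-5-ethoxy-2-(4-methoxyphenyl)-4H-chromen-4-one
Conditions: HCl (1.25 M in MeOH), THF, 45 °C
Reagents that add atoms: none
Why: Acid-catalysed acetal exchange with methanol removes both methoxymethyl groups, while the benzyl, ethyl and methyl ethers and the pyranone are stable to dilute methanolic acid.

Step 12
Reactants: 23 7-(benzyloxy)-8-(2,6-dihydroxy-4-methoxyphenyl)-5-ethoxy-2-(4-methoxyphenyl)-4H-chromen-4-one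
Product: 24 7-(benzyloxy)-8-(2,6-dihydroxy-3-iodo-4-methoxyphenyl)-5-ethoxy-2-(4-methoxyphenyl)-4H-chromen-4-one (racemic about the axis)
Conditions: NIS (1.0 equiv), DMF, −30 → 0 °C
Reagents that add atoms: N-iodosuccinimide, O=C1CCC(=O)N1I
Why: Electrophilic aromatic iodination should take place on the free 5-methoxyresorcinol ring, by far the most electron-rich arene present, and because its two open positions are equivalent mono-iodination gives one constitution, the axis becoming a stereogenic element formed as the racemate.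

Step 13
Reactants: 24 7-(benzyloxy)-8-(2,6-dihydroxy-3-iodo-4-methoxyphenyl)-5-ethoxy-2-(4-methoxyphenyl)-4H-chromen-4-one; 25 1-(benzyloxy)-4-ethynylbenzene
Product: 27 7-(benzyloxy)-8-{2-[4-(benzyloxy)phenyl]-7-hydroxy-5-methoxy-4-oxo-4H-chromen-8-yl}-5-ethoxy-2-(4-methoxyphenyl)-4H-chromen-4-one, via ynone 26 (not isolated)
Conditions: PdCl2(dppf) (5 mol%), CO (5 bar), Et2NH, DMF, 80 °C
Reagents that add atoms: carbon monoxide, [C-]#[O+]
Why: In this carbonylative Sonogashira annulation of an ortho-iodophenol, zerovalent palladium inserts into the C–I bond, CO insertion and alkynylation give ynone 26, and in the secondary-amine medium the only hydroxyl ortho to the new acyl group closes ring C of unit 2 in the 6-endo sense, the other hydroxyl being para to the acyl group and unable to compete.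

Step 14
Reactants: 27 7-(benzyloxy)-8-{2-[4-(benzyloxy)phenyl]-7-hydroxy-5-methoxy-4-oxo-4H-chromen-8-yl}-5-ethoxy-2-(4-methoxyphenyl)-4H-chromen-4-one
Product: 28 5,7-dihydroxy-8-[5,7-dihydroxy-2-(4-hydroxyphenyl)-4-oxo-4H-chromen-8-yl]-2-(4-methoxyphenyl)-4H-chromen-4-one (target, racemic about the axis)
Conditions: BCl3 (excess), pentamethylbenzene, CH2Cl2, −78 °C → rt; MeOH, then aq. HCl
Reagents that add atoms: none
Why: BCl3 ionises the two benzyl ethers at low temperature with pentamethylbenzene trapping the benzyl cations, and on warming cleaves the 5-methyl and 5-ethyl ethers through their six-membered boron chelates with the C4 carbonyls (chelation-controlled peri-dealkylation), whereas the unchelated methyl ether on ring B of unit 1 should be inert.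

**Compound list**

1 | 5-methoxyresorcinol | COc1cc(O)cc(O)c1 | starting material
2 | 1-methoxy-3,5-bis(methoxymethoxy)benzene | COCOc1cc(OC)cc(OCOC)c1 | intermediate
3 | [4-methoxy-2,6-bis(methoxymethoxy)phenyl]lithium | [Li]c1c(OCOC)cc(OC)cc1OCOC | intermediate
4 | 4-methoxy-2,6-bis(methoxymethoxy)benzaldehyde | O=Cc1c(OCOC)cc(OC)cc1OCOC | intermediate
5 | 2-ethynyl-5-methoxy-1,3-bis(methoxymethoxy)benzene | C#Cc1c(OCOC)cc(OC)cc1OCOC | intermediate
6 | lithium [4-methoxy-2,6-bis(methoxymethoxy)phenyl]acetylide | [Li]C#Cc1c(OCOC)cc(OC)cc1OCOC | intermediate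
7 | lithium 2-[4-methoxy-2,6-bis(methoxymethoxy)phenyl]ethynolate | [Li]OC#Cc1c(OCOC)cc(OC)cc1OCOC | intermediate
8 | triisopropyl({[4-methoxy-2,6-bis(methoxymethoxy)phenyl]ethynyl}oxy)silane | CC(C)[Si](OC#Cc1c(OCOC)cc(OC)cc1OCOC)(C(C)C)C(C)C | intermediate
9 | 3-ethoxycyclobut-2-en-1-one | CCOC1=CC(=O)C1 | starting material
10 | 3-ethoxybuta-1,3-dien-1-one | CCOC(=C)C=C=O | intermediate
11 | 4-(1-ethoxyvinyl)-2-[4-methoxy-2,6-bis(methoxymethoxy)phenyl]-3-[(triisopropylsilyl)oxy]cyclobut-2-en-1-one (racemic) | CCOC(=C)C1C(=O)C(c2c(OCOC)cc(OC)cc2OCOC)=C1O[Si](C(C)C)(C(C)C)C(C)C | intermediate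
12 | 5-ethoxy-2-[4-methoxy-2,6-bis(methoxymethoxy)phenyl]-3-[(triisopropylsilyl)oxy]hexa-1,3,5-trien-1-one, ketene-bearing carbon and ethoxyvinyl group cis on the central double bond | CCOC(=C)/C=C(/O[Si](C(C)C)(C(C)C)C(C)C)C(=C=O)c1c(OCOC)cc(OC)cc1OCOC | intermediate
13 | 5-ethoxy-2-[4-methoxy-2,6-bis(methoxymethoxy)phenyl]-3-[(triisopropylsilyl)oxy]cyclohexa-2,4-dien-1-one | CCOC1=CC(O[Si](C(C)C)(C(C)C)C(C)C)=C(c2c(OCOC)cc(OC)cc2OCOC)C(=O)C1 | intermediate
14 | 4-ethoxy-4'-methoxy-2',6'-bis(methoxymethoxy)-6-[(triisopropylsilyl)oxy]biphenyl-2-ol | CCOc1cc(O)c(-c2c(OCOC)cc(OC)cc2OCOC)c(O[Si](C(C)C)(C(C)C)C(C)C)c1 | intermediate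
15 | {[6-(benzyloxy)-4-ethoxy-4'-methoxy-2',6'-bis(methoxymethoxy)biphenyl-2-yl]oxy}triisopropylsilane | CCOc1cc(OCc2ccccc2)c(-c2c(OCOC)cc(OC)cc2OCOC)c(O[Si](C(C)C)(C(C)C)C(C)C)c1 | intermediate
16 | 6-(benzyloxy)-4-ethoxy-4'-methoxy-2',6'-bis(methoxymethoxy)biphenyl-2-ol | CCOc1cc(O)c(-c2c(OCOC)cc(OC)cc2OCOC)c(OCc2ccccc2)c1 | intermediate
17 | 4-(benzyloxy)-6-ethoxy-2-hydroxy-3-[4-methoxy-2,6-bis(methoxymethoxy)phenyl]benzaldehyde | CCOc1cc(OCc2ccccc2)c(-c2c(OCOC)cc(OC)cc2OCOC)c(O)c1C=O | intermediate
18 | 1-ethynyl-4-methoxybenzene | C#Cc1ccc(OC)cc1 | starting material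
19 | lithium (4-methoxyphenyl)acetylide | [Li]C#Cc1ccc(OC)cc1 | intermediate
20 | 3-(benzyloxy)-5-ethoxy-6-[1-hydroxy-3-(4-methoxyphenyl)prop-2-yn-1-yl]-2-[4-methoxy-2,6-bis(methoxymethoxy)phenyl]phenol (racemic) | CCOc1cc(OCc2ccccc2)c(-c2c(OCOC)cc(OC)cc2OCOC)c(O)c1C(O)C#Cc1ccc(OC)cc1 | intermediate
21 | 1-{4-(benzyloxy)-6-ethoxy-2-hydroxy-3-[4-methoxy-2,6-bis(methoxymethoxy)phenyl]phenyl}-3-(4-methoxyphenyl)prop-2-yn-1-one | CCOc1cc(OCc2ccccc2)c(-c2c(OCOC)cc(OC)cc2OCOC)c(O)c1C(=O)C#Cc1ccc(OC)cc1 | intermediate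
22 | 7-(benzyloxy)-5-ethoxy-2-(4-methoxyphenyl)-8-[4-methoxy-2,6-bis(methoxymethoxy)phenyl]-4H-chromen-4-one | CCOc1cc(OCc2ccccc2)c(-c2c(OCOC)cc(OC)cc2OCOC)c2oc(-c3ccc(OC)cc3)cc(=O)c12 | intermediate
23 | 7-(benzyloxy)-8-(2,6-dihydroxy-4-methoxyphenyl)-5-ethoxy-2-(4-methoxyphenyl)-4H-chromen-4-one | CCOc1cc(OCc2ccccc2)c(-c2c(O)cc(OC)cc2O)c2oc(-c3ccc(OC)cc3)cc(=O)c12 | intermediate
24 | 7-(benzyloxy)-8-(2,6-dihydroxy-3-iodo-4-methoxyphenyl)-5-ethoxy-2-(4-methoxyphenyl)-4H-chromen-4-one (racemic about the axis) | CCOc1cc(OCc2ccccc2)c(-c2c(O)cc(OC)c(I)c2O)c2oc(-c3ccc(OC)cc3)cc(=O)c12 | intermediate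
25 | 1-(benzyloxy)-4-ethynylbenzene | C#Cc1ccc(OCc2ccccc2)cc1 | starting material
26 | 7-(benzyloxy)-8-(3-{3-[4-(benzyloxy)phenyl]prop-2-ynoyl}-2,6-dihydroxy-4-methoxyphenyl)-5-ethoxy-2-(4-methoxyphenyl)-4H-chromen-4-one | CCOc1cc(OCc2ccccc2)c(-c2c(O)cc(OC)c(C(=O)C#Cc3ccc(OCc4ccccc4)cc3)c2O)c2oc(-c3ccc(OC)cc3)cc(=O)c12 | intermediate
27 | 7-(benzyloxy)-8-{2-[4-(benzyloxy)phenyl]-7-hydroxy-5-methoxy-4-oxo-4H-chromen-8-yl}-5-ethoxy-2-(4-methoxyphenyl)-4H-chromen-4-one (racemic about the axis) | CCOc1cc(OCc2ccccc2)c(-c2c(O)cc(OC)c3c(=O)cc(-c4ccc(OCc5ccccc5)cc4)oc23)c2oc(-c3ccc(OC)cc3)cc(=O)c12 | intermediate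
28 | 5,7-dihydroxy-8-[5,7-dihydroxy-2-(4-hydroxyphenyl)-4-oxo-4H-chromen-8-yl]-2-(4-methoxyphenyl)-4H-chromen-4-one (racemic about the axis) | COc1ccc(-c2cc(=O)c3c(O)cc(O)c(-c4c(O)cc(O)c5c(=O)cc(-c6ccc(O)cc6)oc45)c3o2)cc1 | target

**Step count**

Total steps: 14. Longest linear sequence: 14 steps (1 → 28); compounds 9, 18 and 25 are purchased.

**Steps most likely to fail**

Step 5. The ethoxy-stabilised cyclobutenone may open too slowly, so that the vinylketene dimerises or the siloxyalkyne isomerises by silyl shift before the [2+2] union, or the crowded ketene–alkyne addition may not occur. The fallback makes the axis by Suzuki–Miyaura coupling at the flavone stage, which is known chemistry. It sets out from compound 2: aryllithium 3 is trapped with 2-isopropoxy-4,4,5,5-tetramethyl-1,3,2-dioxaborolane to give 2-[4-methoxy-2,6-bis(methoxymethoxy)phenyl]-4,4,5,5-tetramethyl-1,3,2-dioxaborolane F1. Commercial acacetin is benzylated at the unchelated 7-hydroxyl (BnBr, K2CO3, acetone) to 7-(benzyloxy)-5-hydroxy-2-(4-methoxyphenyl)-4H-chromen-4-one F2. This is ethylated at the chelated 5-hydroxyl (EtI, Cs2CO3, DMF, 60 °C) to 7-(benzyloxy)-5-ethoxy-2-(4-methoxyphenyl)-4H-chromen-4-one F3. Iodination at C8, the site expected for fully etherified 5,7-dioxygenated flavones (I2, CF3CO2Ag, CH2Cl2), gives 7-(benzyloxy)-5-ethoxy-8-iodo-2-(4-methoxyphenyl)-4H-chromen-4-one F4. Coupling of F1 with F4 (Pd(OAc)2, SPhos, K3PO4, toluene/H2O, 100 °C) should give compound 22, where the route is rejoined before step 11.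

Step 13. Oxidative addition into the hindered, electron-rich C–I bond may be slow, alkynylation may outrun CO uptake and lead to furan closure, or the ynone may close in the 5-exo sense. The fallback leaves the palladium chemistry (and the iodination of step 12) and sets out from compound 23. Friedel–Crafts acetylation of the free resorcinol ring (AcOH, BF3·OEt2, 90 °C; both open positions equivalent) gives 8-(3-acetyl-2,6-dihydroxy-4-methoxyphenyl)-7-(benzyloxy)-5-ethoxy-2-(4-methoxyphenyl)-4H-chromen-4-one F5. Its polyanion (LiN(SiMe3)2, 5 equiv, THF, −78 °C) is C-aroylated with 4-(benzyloxy)benzoyl chloride in a Claisen-type condensation to 7-(benzyloxy)-8-(3-{3-[4-(benzyloxy)phenyl]-3-oxopropanoyl}-2,6-dihydroxy-4-methoxyphenyl)-5-ethoxy-2-(4-methoxyphenyl)-4H-chromen-4-one F6. Acid cyclodehydration (AcOH, cat. H2SO4, 95 °C) through the only hydroxyl ortho to the diketone returns the route to compound 27.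

Step 14. Cleavage of the chelated ethyl ether may stall, liberated benzyl cations may alkylate the electron-rich rings, or long exposure may begin to attack the ring B methyl ether. The fallback separates the two tasks and sets out from compound 27. Hydrogenolysis (H2, Pd/C, EtOAc/MeOH, rt) removes both benzyl groups without generating cations and gives 5-ethoxy-7-hydroxy-8-[7-hydroxy-2-(4-hydroxyphenyl)-5-methoxy-4-oxo-4H-chromen-8-yl]-2-(4-methoxyphenyl)-4H-chromen-4-one F7. Chelation-controlled dealkylation of the two peri ethers with AlCl3 in MeCN at 80 °C, which spares unchelated aryl methyl ethers, then gives compound 28.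

**Further compounds**

F1 | step 5 | 2-[4-methoxy-2,6-bis(methoxymethoxy)phenyl]-4,4,5,5-tetramethyl-1,3,2-dioxaborolane | COCOc1cc(OC)cc(OCOC)c1B1OC(C)(C)C(C)(C)O1
F2 | step 5 | 7-(benzyloxy)-5-hydroxy-2-(4-methoxyphenyl)-4H-chromen-4-one | COc1ccc(-c2cc(=O)c3c(O)cc(OCc4ccccc4)cc3o2)cc1
F3 | step 5 | 7-(benzyloxy)-5-ethoxy-2-(4-methoxyphenyl)-4H-chromen-4-one | CCOc1cc(OCc2ccccc2)cc2oc(-c3ccc(OC)cc3)cc(=O)c12
F4 | step 5 | 7-(benzyloxy)-5-ethoxy-8-iodo-2-(4-methoxyphenyl)-4H-chromen-4-one | CCOc1cc(OCc2ccccc2)c(I)c2oc(-c3ccc(OC)cc3)cc(=O)c12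
F5 | step 13 | 8-(3-acetyl-2,6-dihydroxy-4-methoxyphenyl)-7-(benzyloxy)-5-ethoxy-2-(4-methoxyphenyl)-4H-chromen-4-one | CCOc1cc(OCc2ccccc2)c(-c2c(O)cc(OC)c(C(C)=O)c2O)c2oc(-c3ccc(OC)cc3)cc(=O)c12
F6 | step 13 | 7-(benzyloxy)-8-(3-{3-[4-(benzyloxy)phenyl]-3-oxopropanoyl}-2,6-dihydroxy-4-methoxyphenyl)-5-ethoxy-2-(4-methoxyphenyl)-4H-chromen-4-one | CCOc1cc(OCc2ccccc2)c(-c2c(O)cc(OC)c(C(=O)CC(=O)c3ccc(OCc4ccccc4)cc3)c2O)c2oc(-c3ccc(OC)cc3)cc(=O)c12
F7 | step 14 | 5-ethoxy-7-hydroxy-8-[7-hydroxy-2-(4-hydroxyphenyl)-5-methoxy-4-oxo-4H-chromen-8-yl]-2-(4-methoxyphenyl)-4H-chromen-4-one | CCOc1cc(O)c(-c2c(O)cc(OC)c3c(=O)cc(-c4ccc(O)cc4)oc23)c2oc(-c3ccc(OC)cc3)cc(=O)c12
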